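**Retrosynthetic overview**
1. Ring C (bromo-dimethylcyclohexanol) is closed last: 14,15-bromonium ion, attack by the CH2 of a C11 exo-methylene, capture of the C11 cation by the neighbouring C10 acetate (geranylgeranyl numbering).
2. The allylic acetate comes from an α-methylene ketone, made from a bromo γ-lactone and a 2-lithio-1,5-diene (from 6-methylhept-5-en-2-one); ring B (cyclopentanol) is closed by an intramolecular aldol (C1–C9 bond).
3. Ring A is closed first: 6,7-bromonium ion, attack by the 2,3-olefin, capture of the C3 cation by the ester oxygen, then acid equilibration to the axial C–O bond.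
4. The acyclic (E,E)-diene ester comes from two carboalumination/cross-coupling cycles on a C4 alkyne, a C4 alkynyl bromide and tert-butyl bromoacetate.
5. Order of ring formation: A (bromocyclohexane) → B (cyclopentanol) → C (bromocyclohexanol).

Assumption 1: the skeleton is taken to arise in nature from a geranylgeranyl chain by bromonium-initiated closure of the 6,7- onto the 2,3-olefin with oxygen capture at C3, C1–C9 bond formation, and bromonium-initiated closure of the 14,15-olefin onto a C11 exo-methylene with oxygen capture at C11.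
Assumption 2: in steps 5 and 12 the catalyst antipode that delivers bromine to the Si face of the olefinic CH carbon is used; it is identified by screening both antipodes.
Assumption 3: hydrindanes are named by indene numbering (C1 side chain, C2 hydroxyl, C3a angular methyl, C4 bromine, C7 tertiary carbinol).

Step 1
Reactants: 1 tert-butyl(but-3-yn-1-yloxy)dimethylsilane
Product: 3 tert-butyl{[(3E)-4-iodo-3-methylbut-3-en-1-yl]oxy}dimethylsilane, via dimethylalkenylaluminium 2 (not isolated)
Conditions: Me3Al (2 equiv), Cp2ZrCl2 (0.2 equiv), CH2Cl2, 0 °C to rt; then I2, THF, −30 °C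
Reagents that add atoms: trimethylaluminium, C[Al](C)C; iodine, II
Why: Zirconium-catalysed carboalumination (Negishi) adds methyl and aluminium syn across the terminal alkyne with aluminium at the terminus, and iodinolysis with retention gives the (E)-alkenyl iodide, which fixes the geometry of the olefin that later carries the bromonium ion.

Step 2
Reactants: 3 tert-butyl{[(3E)-4-iodo-3-methylbut-3-en-1-yl]oxy}dimethylsilane; 4 (4-bromobut-1-yn-1-yl)trimethylsilane
Product: 7 tert-butyldimethyl{[(3E)-3-methyloct-3-en-7-yn-1-yl]oxy}silane, via alkylzinc bromide 5 (not isolated), via bis-silyl enyne 6 (not isolated)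
Conditions: 4, Zn, LiCl, THF, 50 °C; then 3, Pd(dppf)Cl2 (3 mol %), THF, rt; then K2CO3, MeOH, rt
Reagents that add atoms: none
Why: Zinc insertion into the primary bromide and Negishi cross-coupling with the alkenyl iodide join sp3 to sp2 carbon with retention of the E geometry, and methanolysis cleaves only the alkynyl C–Si bond, leaving the TBS ether.

Step 3
Reactants: 7 tert-butyldimethyl{[(3E)-3-methyloct-3-en-7-yn-1-yl]oxy}silane
Product: 9 tert-butyl{[(3E,7E)-8-iodo-3,7-dimethylocta-3,7-dien-1-yl]oxy}dimethylsilane, via dimethyldienylaluminium 8 (not isolated)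
Conditions: Me3Al (2 equiv), Cp2ZrCl2 (0.2 equiv), CH2Cl2, 0 °C to rt; then I2, THF, −30 °C
Reagents that add atoms: trimethylaluminium, C[Al](C)C; iodine, II
Why: A second syn carboalumination/iodinolysis, chemoselective for the terminal alkyne over the trisubstituted olefin, sets the second (E)-trisubstituted double bond.

Step 4
Reactants: 9 tert-butyl{[(3E,7E)-8-iodo-3,7-dimethylocta-3,7-dien-1-yl]oxy}dimethylsilane; 10 tert-butyl bromoacetate
Product: 12 tert-butyl (3E,7E)-10-{[tert-butyl(dimethyl)silyl]oxy}-4,8-dimethyldeca-3,7-dienoate, via BrZnCH2CO2t-Bu 11 (not isolated)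
Conditions: 10, Zn, THF, 40 °C; then 9, Pd2(dba)3 (2 mol %), XPhos (8 mol %), THF, 50 °C
Reagents that add atoms: none
Why: Palladium-catalysed cross-coupling of the zinc ester enolate (Reformatsky reagent) with the alkenyl iodide gives the β,γ-unsaturated tert-butyl ester with retention of geometry under non-basic conditions that do not move the double bond into conjugation.

Step 5
Reactants: 12 tert-butyl (3E,7E)-10-{[tert-butyl(dimethyl)silyl]oxy}-4,8-dimethyldeca-3,7-dienoate
Product: 14 (3aS,4S,5S,7aR)-5-bromo-4-(2-hydroxyethyl)-4,7a-dimethylhexahydro-1-benzofuran-2(3H)-one, via trans-fused silyl lactone 13 (not isolated)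
Conditions: 1,3-dibromo-5,5-dimethylhydantoin (0.55 equiv), 3,3'-bis(2,4,6-triisopropylphenyl)-1,1'-binaphthalene-2,2'-diyl N-triflylthiophosphoramide (10 mol %, the antipode that furnishes the (5S) lactone), toluene–CH2Cl2, −78 °C; then MeSO3H (3 equiv), CH2Cl2, 0 °C to rt; aq NaHCO3
Reagents that add atoms: 1,3-dibromo-5,5-dimethylhydantoin, CC1(C)N(Br)C(=O)N(Br)C1=O
Why: Proposed new method: the Lewis-basic P=S group of the chiral catalyst takes Br+ from the hydantoin and hands it to the Si face of C7 of the more electron-rich 7,8-olefin (the 3,4-olefin is deactivated by the allylic ester), the bromonium ion is opened by C3 of the 3,4-olefin through a chair transition state so that the E,E geometry gives equatorial bromine cis to the new quaternary methyl and the two side arms trans-diequatorial, the tert-butyl ester oxygen captures the tertiary cation with loss of isobutene to give the kinetic trans-fused lactone, and MeSO3H then reversibly ionises the tertiary C–O bond so that the lactone settles in the cis-fused form with axial C–O (relief of the 1,3-diaxial methyl/methyl contact) while the TBS group is lost; the closest known reaction types are chiral Lewis-base-catalysed enantioselective bromonium cyclisation of homogeranyl arenes, the racemic bromolactonising cyclisation of homogeranic acid and the acid epimerisation of trans-fused terpenoid γ-lactones.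

Step 6
Reactants: 15 6-methylhept-5-en-2-one
Product: 16 N'-(6-methylhept-5-en-2-ylidene)-2,4,6-tri(propan-2-yl)benzenesulfonohydrazide
Conditions: 2,4,6-triisopropylbenzenesulfonohydrazide, cat. HCl, MeOH, rt
Reagents that add atoms: 2,4,6-tri(propan-2-yl)benzenesulfonohydrazide, NNS(=O)(=O)c1c(C(C)C)cc(C(C)C)cc1C(C)C
Why: Acid-catalysed condensation of the ketone with the sulfonyl hydrazide gives the arenesulfonylhydrazone needed for a Shapiro reaction.

Step 7
Reactants: 16 N'-(6-methylhept-5-en-2-ylidene)-2,4,6-tri(propan-2-yl)benzenesulfonohydrazide; 14 (3aS,4S,5S,7aR)-5-bromo-4-(2-hydroxyethyl)-4,7a-dimethylhexahydro-1-benzofuran-2(3H)-one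
Product: 18 1-[(1S,2S,3S,6R)-3-bromo-6-hydroxy-2-(2-hydroxyethyl)-2,6-dimethylcyclohexyl]-7-methyl-3-methylideneoct-6-en-2-one, via alkenyllithium 17 (not isolated)
Conditions: 16 (3.2 equiv), n-BuLi (6.4 equiv), TMEDA, hexane–THF, −78 to 0 °C; then 14, THF, −78 °C; aq NH4Cl
Reagents that add atoms: none
Why: The Shapiro reaction deprotonates the hydrazone at the methyl group and gives the less substituted alkenyllithium, one equivalent of which deprotonates the primary alcohol while a second adds to the lactone carbonyl to a lithium lactolate that resists further addition and opens on work-up to the α-methylene ketone and the free axial tertiary alcohol, whose C–O bond is not touched.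

Step 8
Reactants: 18 1-[(1S,2S,3S,6R)-3-bromo-6-hydroxy-2-(2-hydroxyethyl)-2,6-dimethylcyclohexyl]-7-methyl-3-methylideneoct-6-en-2-one
Product: 19 2-[(1S,2S,3R,6S)-6-bromo-3-hydroxy-1,3-dimethyl-2-(7-methyl-3-methylidene-2-oxooct-6-en-1-yl)cyclohexyl]acetaldehyde
Conditions: Dess–Martin periodinane, NaHCO3, CH2Cl2, 0 °C
Reagents that add atoms: none
Why: Dess–Martin oxidation converts the primary alcohol into the aldehyde under buffered, non-enolising conditions while the tertiary alcohol, the enone and the secondary bromide are inert.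

Step 9
Reactants: 19 2-[(1S,2S,3R,6S)-6-bromo-3-hydroxy-1,3-dimethyl-2-(7-methyl-3-methylidene-2-oxooct-6-en-1-yl)cyclohexyl]acetaldehyde
Product: 20 1-[(1S,2R,3aS,4S,7R,7aS)-4-bromo-2,7-dihydroxy-3a,7-dimethyloctahydro-1H-inden-1-yl]-6-methyl-2-methylidenehept-5-en-1-one
Conditions: LiN(SiMe3)2 (1.1 equiv), THF, −78 to −40 °C; AcOH (1.2 equiv), −78 °C
Reagents that add atoms: none
Why: Intramolecular aldol addition, in which the ketone can enolise only towards the ring-bound CH2 (its other α-carbon is the methylidene carbon) and the aldehyde enolate has no feasible ring closure and therefore only exchanges protons, closes the five-membered ring through a lithium-chelated chair-like transition state that places hydroxyl and acyl group cis on the α face, away from the angular methyl and the C7 substituents, the trans ring fusion following from the two diequatorial arms.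

Step 10
Reactants: 20 1-[(1S,2R,3aS,4S,7R,7aS)-4-bromo-2,7-dihydroxy-3a,7-dimethyloctahydro-1H-inden-1-yl]-6-methyl-2-methylidenehept-5-en-1-one
Product: 21 (1S,2R,3aS,4S,7R,7aS)-4-bromo-1-[(1R)-1-hydroxy-6-methyl-2-methylidenehept-5-en-1-yl]-3a,7-dimethyloctahydro-1H-indene-2,7-diol
Conditions: Et2BOMe (1.2 equiv), THF–MeOH 4:1, −78 °C; NaBH4; AcOH, MeOH co-evaporation
Reagents that add atoms: none
Why: Narasaka–Prasad reduction, in which the boron chelate of the β-hydroxy ketone is attacked by external hydride axially with the ring carbinol substituent equatorial, gives the 1,3-syn diol and hence the (R) carbinol by 1,2-reduction of the activated carbonyl.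

Step 11
Reactants: 21 (1S,2R,3aS,4S,7R,7aS)-4-bromo-1-[(1R)-1-hydroxy-6-methyl-2-methylidenehept-5-en-1-yl]-3a,7-dimethyloctahydro-1H-indene-2,7-diol
Product: 23 (1R)-1-[(1R,2R,3aS,4S,7R,7aS)-4-bromo-7-hydroxy-3a,7-dimethyl-2-[(triethylsilyl)oxy]octahydro-1H-inden-1-yl]-6-methyl-2-methylidenehept-5-en-1-yl acetate, via mono-silyl diol 22 (not isolated)
Conditions: Et3SiCl (1.1 equiv), imidazole, CH2Cl2, −20 °C; then Ac2O, DMAP, pyridine, rt
Reagents that add atoms: chlorotriethylsilane, CC[Si](Cl)(CC)CC; acetic anhydride, CC(=O)OC(C)=O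
Why: Selective silylation, in which chlorotriethylsilane takes the ring carbinol with one α-branch in preference to the allylic carbinol flanked by two branched carbons, is followed in the same flask by DMAP-catalysed acetylation of the remaining secondary alcohol, the tertiary alcohol staying free.

Step 12
Reactants: 23 (1R)-1-[(1R,2R,3aS,4S,7R,7aS)-4-bromo-7-hydroxy-3a,7-dimethyl-2-[(triethylsilyl)oxy]octahydro-1H-inden-1-yl]-6-methyl-2-methylidenehept-5-en-1-yl acetate
Product: 25 (R)-[(1S,2R,3aS,4S,7R,7aS)-4-bromo-2,7-dihydroxy-3a,7-dimethyloctahydro-1H-inden-1-yl][(1R,4S)-4-bromo-1-hydroxy-3,3-dimethylcyclohexyl]methyl acetate (CNP0166243.1), via silyl-protected bromocycle 24 (not isolated)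
Conditions: 1,3-dibromo-5,5-dimethylhydantoin (0.55 equiv), catalyst of step 5 (10 mol %, whichever antipode furnishes 24), CH2Cl2–toluene, −78 °C; H2O–THF, Et3N, 0 °C; then HF·pyridine, THF, 0 °C
Reagents that add atoms: 1,3-dibromo-5,5-dimethylhydantoin, CC1(C)N(Br)C(=O)N(Br)C1=O; water, O
Why: Proposed new method: the same chiral Lewis base delivers Br+ to the Si face of C5 of the only electron-rich olefin, the CH2 terminus of the 1,1-disubstituted olefin (itself deactivated towards Br+ by the allylic acetate) attacks the tertiary bromonium carbon through a chair to give the six-membered ring with equatorial bromine, the tertiary cation is captured by the carbonyl oxygen of the neighbouring acetate on the face that keeps the bulky carbinyl substituent equatorial (C–O axial, cis to bromine), water opens the acetoxonium ion to the hydroxy acetate, which rests as the secondary acetate, and HF·pyridine removes the silyl ether; the closest known reaction types are bromonium-induced cyclisation of myrcene-type 1,1-disubstituted olefins to ochtodane rings, chiral Lewis-base-catalysed bromocyclisation and Woodward-type acetoxonium hydrolysis.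

**Compound list**
1 | tert-butyl(but-3-yn-1-yloxy)dimethylsilane | C#CCCO[Si](C)(C)C(C)(C)C | starting material
2 | [(1E)-4-{[tert-butyl(dimethyl)silyl]oxy}-2-methylbut-1-en-1-yl]dimethylaluminium | C[Al](C)/C=C(\C)CCO[Si](C)(C)C(C)(C)C | intermediate
3 | tert-butyl{[(3E)-4-iodo-3-methylbut-3-en-1-yl]oxy}dimethylsilane | I/C=C(\C)CCO[Si](C)(C)C(C)(C)C | intermediate
4 | (4-bromobut-1-yn-1-yl)trimethylsilane | C[Si](C)(C)C#CCCBr | starting material
5 | bromo[4-(trimethylsilyl)but-3-yn-1-yl]zinc | C[Si](C)(C)C#CCC[Zn]Br | intermediate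
6 | tert-butyldimethyl{[(3E)-3-methyl-8-(trimethylsilyl)oct-3-en-7-yn-1-yl]oxy}silane | C[Si](C)(C)C#CCC/C=C(\C)CCO[Si](C)(C)C(C)(C)C | intermediate
7 | tert-butyldimethyl{[(3E)-3-methyloct-3-en-7-yn-1-yl]oxy}silane | C#CCC/C=C(\C)CCO[Si](C)(C)C(C)(C)C | intermediate
8 | [(1E,5E)-8-{[tert-butyl(dimethyl)silyl]oxy}-2,6-dimethylocta-1,5-dien-1-yl]dimethylaluminium | C[Al](C)/C=C(\C)CC/C=C(\C)CCO[Si](C)(C)C(C)(C)C | intermediate
9 | tert-butyl{[(3E,7E)-8-iodo-3,7-dimethylocta-3,7-dien-1-yl]oxy}dimethylsilane | I/C=C(\C)CC/C=C(\C)CCO[Si](C)(C)C(C)(C)C | intermediate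
10 | tert-butyl bromoacetate | CC(C)(C)OC(=O)CBr | starting material
11 | bromo(2-tert-butoxy-2-oxoethyl)zinc | CC(C)(C)OC(=O)C[Zn]Br | intermediate
12 | tert-butyl (3E,7E)-10-{[tert-butyl(dimethyl)silyl]oxy}-4,8-dimethyldeca-3,7-dienoate | CC(C)(C)OC(=O)C/C=C(\C)CC/C=C(\C)CCO[Si](C)(C)C(C)(C)C | intermediate
13 | (3aS,4S,5S,7aS)-5-bromo-4-(2-{[tert-butyl(dimethyl)silyl]oxy}ethyl)-4,7a-dimethylhexahydro-1-benzofuran-2(3H)-one (trans-fused) | CC(C)(C)[Si](C)(C)OCC[C@]1(C)[C@@H](Br)CC[C@]2(C)OC(=O)C[C@@H]12 | intermediate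
14 | (3aS,4S,5S,7aR)-5-bromo-4-(2-hydroxyethyl)-4,7a-dimethylhexahydro-1-benzofuran-2(3H)-one (cis-fused) | OCC[C@]1(C)[C@@H](Br)CC[C@@]2(C)OC(=O)C[C@@H]12 | intermediate
15 | 6-methylhept-5-en-2-one | CC(=O)CCC=C(C)C | starting material
16 | N'-(6-methylhept-5-en-2-ylidene)-2,4,6-tri(propan-2-yl)benzenesulfonohydrazide | CC(CCC=C(C)C)=NNS(=O)(=O)c1c(C(C)C)cc(C(C)C)cc1C(C)C | intermediate
17 | (6-methylhepta-1,5-dien-2-yl)lithium | [Li]C(=C)CCC=C(C)C | intermediate
18 | 1-[(1S,2S,3S,6R)-3-bromo-6-hydroxy-2-(2-hydroxyethyl)-2,6-dimethylcyclohexyl]-7-methyl-3-methylideneoct-6-en-2-one | OCC[C@]1(C)[C@@H](Br)CC[C@@](C)(O)[C@H]1CC(=O)C(=C)CCC=C(C)C | intermediate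
19 | 2-[(1S,2S,3R,6S)-6-bromo-3-hydroxy-1,3-dimethyl-2-(7-methyl-3-methylidene-2-oxooct-6-en-1-yl)cyclohexyl]acetaldehyde | O=CC[C@]1(C)[C@@H](Br)CC[C@@](C)(O)[C@H]1CC(=O)C(=C)CCC=C(C)C | intermediate
20 | 1-[(1S,2R,3aS,4S,7R,7aS)-4-bromo-2,7-dihydroxy-3a,7-dimethyloctahydro-1H-inden-1-yl]-6-methyl-2-methylidenehept-5-en-1-one | C=C(CCC=C(C)C)C(=O)[C@@H]1[C@H](O)C[C@]2(C)[C@@H](Br)CC[C@@](C)(O)[C@@H]12 | intermediate
21 | (1S,2R,3aS,4S,7R,7aS)-4-bromo-1-[(1R)-1-hydroxy-6-methyl-2-methylidenehept-5-en-1-yl]-3a,7-dimethyloctahydro-1H-indene-2,7-diol | O[C@H]([C@@H]1[C@H](O)C[C@]2(C)[C@@H](Br)CC[C@@](C)(O)[C@@H]12)C(=C)CCC=C(C)C | intermediate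
22 | (1R)-1-[(1R,2R,3aS,4S,7R,7aS)-4-bromo-7-hydroxy-3a,7-dimethyl-2-[(triethylsilyl)oxy]octahydro-1H-inden-1-yl]-6-methyl-2-methylidenehept-5-en-1-ol | O[C@H]([C@@H]1[C@H](O[Si](CC)(CC)CC)C[C@]2(C)[C@@H](Br)CC[C@@](C)(O)[C@@H]12)C(=C)CCC=C(C)C | intermediate
23 | (1R)-1-[(1R,2R,3aS,4S,7R,7aS)-4-bromo-7-hydroxy-3a,7-dimethyl-2-[(triethylsilyl)oxy]octahydro-1H-inden-1-yl]-6-methyl-2-methylidenehept-5-en-1-yl acetate | CC(=O)O[C@H]([C@@H]1[C@H](O[Si](CC)(CC)CC)C[C@]2(C)[C@@H](Br)CC[C@@](C)(O)[C@@H]12)C(=C)CCC=C(C)C | intermediate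
24 | (R)-[(1R,2R,3aS,4S,7R,7aS)-4-bromo-7-hydroxy-3a,7-dimethyl-2-[(triethylsilyl)oxy]octahydro-1H-inden-1-yl][(1R,4S)-4-bromo-1-hydroxy-3,3-dimethylcyclohexyl]methyl acetate | CC(=O)O[C@H]([C@@H]1[C@H](O[Si](CC)(CC)CC)C[C@]2(C)[C@@H](Br)CC[C@@](C)(O)[C@@H]12)[C@@]1(O)CC[C@H](Br)C(C)(C)C1 | intermediate
25 | (R)-[(1S,2R,3aS,4S,7R,7aS)-4-bromo-2,7-dihydroxy-3a,7-dimethyloctahydro-1H-inden-1-yl][(1R,4S)-4-bromo-1-hydroxy-3,3-dimethylcyclohexyl]methyl acetate | CC(=O)O[C@H]([C@@H]1[C@H](O)C[C@]2(C)[C@@H](Br)CC[C@@](C)(O)[C@@H]12)[C@@]1(O)CC[C@H](Br)C(C)(C)C1 | target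

**Step count**
Total: 12 steps. Longest linear sequence: 11 steps (steps 1–5 and 7–12); step 6 prepares the side-chain reagent.

**Steps most likely to fail and their fallbacks**

Step 5 may fail in enantioselectivity, in the choice between the two olefins, or in the acid equilibration. The fallback sets out from 12 and replaces catalyst control by a bromonium ion of fixed configuration. Shi epoxidation of the more electron-rich 7,8-olefin (fructose-derived ketone antipode that gives the R,R epoxide, KHSO5 as 2KHSO5·KHSO4·K2SO4, K2CO3 buffer, MeCN–dimethoxymethane–H2O, 0 °C) gives tert-butyl (3E)-6-[(2R,3R)-3-(2-{[tert-butyl(dimethyl)silyl]oxy}ethyl)-3-methyloxiran-2-yl]-4-methylhex-3-enoate F1. Li2NiBr4 in THF opens the epoxide at the secondary carbon with inversion to tert-butyl (3E,7S,8R)-7-bromo-10-{[tert-butyl(dimethyl)silyl]oxy}-8-hydroxy-4,8-dimethyldec-3-enoate F2. MeSO3H in (CF3)2CHOH then ionises the tertiary alcohol with participation of bromine; the bromonium ion cyclises and lactonises, and the same acid equilibrates the lactone and removes the silyl ether. The fallback comes back to the route at 14.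

Step 9 may fail because the aldehyde is also enolisable and the α-methylene ketone is a Michael acceptor. The fallback sets out from 18 and makes the enolate from a C–Br bond instead of by deprotonation. Me3SiOTf/Et3N in CH2Cl2 at −78 °C, then N-bromosuccinimide and dilute HCl work-up, gives the 1-bromo derivative of 18 at C1 of the octenone chain F3 (either epimer serves). Dess–Martin oxidation gives the bromo keto aldehyde from F3 F4. CrCl2 (divalent chromium) with catalytic LiI in THF at 0 °C turns the C–Br bond into a chromium enolate that adds to the aldehyde through a chelated chair (Reformatsky-type). The fallback comes back to the route at 20.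

Step 12 may fail in the facial selectivity at the remote olefin or in the capture of the tertiary cation. The fallback sets out from 23 and again fixes the bromonium configuration beforehand. Shi epoxidation of the terminal trisubstituted olefin gives (1R)-1-[(1R,2R,3aS,4S,7R,7aS)-4-bromo-7-hydroxy-3a,7-dimethyl-2-[(triethylsilyl)oxy]octahydro-1H-inden-1-yl]-4-[(2R)-3,3-dimethyloxiran-2-yl]-2-methylidenebutyl acetate F5. Li2NiBr4 in THF gives (1R,5S)-1-[(1R,2R,3aS,4S,7R,7aS)-4-bromo-7-hydroxy-3a,7-dimethyl-2-[(triethylsilyl)oxy]octahydro-1H-inden-1-yl]-5-bromo-6-hydroxy-6-methyl-2-methylideneheptyl acetate F6. MeSO3H in (CF3)2CHOH at 0 °C ionises the tertiary alcohol, the bromonium ion is attacked by the exo-methylene, the acetate captures the cation, the water released opens the acetoxonium ion and the acid removes the silyl ether. The fallback comes back to the route at 25.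

**Further compounds**
F1 | step 5 | tert-butyl (3E)-6-[(2R,3R)-3-(2-{[tert-butyl(dimethyl)silyl]oxy}ethyl)-3-methyloxiran-2-yl]-4-methylhex-3-enoate | CC(C)(C)OC(=O)C/C=C(\C)CC[C@H]1O[C@]1(C)CCO[Si](C)(C)C(C)(C)C
F2 | step 5 | tert-butyl (3E,7S,8R)-7-bromo-10-{[tert-butyl(dimethyl)silyl]oxy}-8-hydroxy-4,8-dimethyldec-3-enoate | CC(C)(C)OC(=O)C/C=C(\C)CC[C@H](Br)[C@](C)(O)CCO[Si](C)(C)C(C)(C)C
F3 | step 9 | 1-bromo derivative of 18 at C1 of the octenone chain (either epimer at CHBr) | OCC[C@]1(C)[C@@H](Br)CC[C@@](C)(O)[C@H]1C(Br)C(=O)C(=C)CCC=C(C)C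
F4 | step 9 | bromo keto aldehyde from F3 (primary alcohol oxidised to the aldehyde) | O=CC[C@]1(C)[C@@H](Br)CC[C@@](C)(O)[C@H]1C(Br)C(=O)C(=C)CCC=C(C)C
F5 | step 12 | (1R)-1-[(1R,2R,3aS,4S,7R,7aS)-4-bromo-7-hydroxy-3a,7-dimethyl-2-[(triethylsilyl)oxy]octahydro-1H-inden-1-yl]-4-[(2R)-3,3-dimethyloxiran-2-yl]-2-methylidenebutyl acetate | CC(=O)O[C@H]([C@@H]1[C@H](O[Si](CC)(CC)CC)C[C@]2(C)[C@@H](Br)CC[C@@](C)(O)[C@@H]12)C(=C)CC[C@H]1OC1(C)C
F6 | step 12 | (1R,5S)-1-[(1R,2R,3aS,4S,7R,7aS)-4-bromo-7-hydroxy-3a,7-dimethyl-2-[(triethylsilyl)oxy]octahydro-1H-inden-1-yl]-5-bromo-6-hydroxy-6-methyl-2-methylideneheptyl acetate | CC(=O)O[C@H]([C@@H]1[C@H](O[Si](CC)(CC)CC)C[C@]2(C)[C@@H](Br)CC[C@@](C)(O)[C@@H]12)C(=C)CC[C@H](Br)C(C)(C)O
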